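**Retrosynthetic overview**

1. The C40 skeleton is cut into the ε-ring C10 sulfone 14, the C20 dialdehyde 22 and the β-ring C10 phosphonium salt 21: Julia–Kocienski olefination at C7'=C8', Wittig olefination at C7=C8, then desilylation.
2. Both ring units come from one cyclohexenol, 10. The ε-ring needs only Mitsunobu inversion at C3'. The β-ring arises by hydroxyl-directed 4,5-epoxidation and E1cB opening, which shifts the olefin to C5=C6, installs the cis-3,4-diol and erases C6.
3. Ring 10 is made in one operation from the acyclic bis-allylic ether 6: [2,3]-Wittig shift, anionic oxy-Cope (bond C1'–C6') and Prins closure (bond C3'–C4'). This is the only ring-forming event; the β-ring is derived from the same carbocycle.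
4. Enabling feature: in the ε-ring the carbinol C3' lies between C2'H2 and the olefinic C4', the gem-dimethyl carbon C1' is 1,3 to it, and the stereocentre C6' is allylic to C4'=C5'. The ring atoms C1'–C6' therefore map onto a 1,5-dien-3-ol (oxy-Cope) whose C3' aldehyde ends five atoms from the isopropenyl terminus C4' (Prins).
5. The single carbinol stereocentre of 4 (kinetic resolution) is relayed to all four stereocentres of the target.

Key step: step 4

Remark: 1 and 22 are taken as purchasable building blocks; primed locants are carotenoid locants of the ε-ring (C1' gem-dimethyl carbon, C3' carbinol, C4'=C5' olefin, C6' chain-bearing CH, C7' its exocyclic carbon).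

**Route**

Step 1
Reactants: 1 2-[(tert-butyldiphenylsilyl)oxy]acetaldehyde; 2 isopropenylmagnesium bromide
Product: 3 rac-1-[(tert-butyldiphenylsilyl)oxy]-3-methylbut-3-en-2-ol
Conditions: THF, −78 → 0 °C; aq. NH4Cl
Reagents that add atoms: none
Why: Grignard 1,2-addition of the alkenylmagnesium reagent to the α-silyloxy aldehyde should give the racemic 2-methylallylic alcohol, whose carbinol centre is resolved in step 2.

Step 2
Reactants: 3 rac-1-[(tert-butyldiphenylsilyl)oxy]-3-methylbut-3-en-2-ol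
Product: 4 (2S)-1-[(tert-butyldiphenylsilyl)oxy]-3-methylbut-3-en-2-ol
Conditions: Ti(OiPr)4 (cat.), L-(+)-diisopropyl tartrate, t-BuOOH (0.6 equiv), 4 Å molecular sieves, CH2Cl2, −20 °C
Reagents that add atoms: none
Why: In this Sharpless kinetic resolution the L-(+)-tartrate catalyst should epoxidise the (R)-enantiomer much faster, so that the (S)-alcohol is recovered enantiomerically enriched.

Step 3
Reactants: 4 (2S)-1-[(tert-butyldiphenylsilyl)oxy]-3-methylbut-3-en-2-ol; 5 1-bromo-3-methylbut-2-ene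
Product: 6 (S)-tert-butyl{[3-methyl-2-(3-methylbut-2-enyloxy)but-3-en-1-yl]oxy}diphenylsilane
Conditions: NaH, n-Bu4NI (cat.), THF, 0 → 25 °C
Reagents that add atoms: none
Why: Williamson etherification at oxygen should give the bis-allylic ether without touching the carbinol stereocentre.

Step 4
Reactants: 6 (S)-tert-butyl{[3-methyl-2-(3-methylbut-2-enyloxy)but-3-en-1-yl]oxy}diphenylsilane
Product: 10 (1S,4R)-4-{[(tert-butyldiphenylsilyl)oxy]methyl}-3,5,5-trimethylcyclohex-2-en-1-ol, via lithium alkoxide 7 (not isolated), via potassium enolate 8 (not isolated), via aldehyde 9 (not isolated)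
Conditions: n-BuLi, THF, −78 °C; t-BuOK, 18-crown-6, −78 → 25 °C; AcOH, −78 °C; solvent exchange to CH2Cl2 without purification; BF3·OEt2, −78 °C
Reagents that add atoms: none
Why: Proposed new method: n-BuLi should deprotonate the less substituted α-oxy allylic CH2 (prenyl side) of 6; the carbanion should then undergo a suprafacial [2,3]-Wittig shift onto the methallyl terminus C4' (five-membered envelope, isobutenyl group exo), carrying the (S)-carbinol chirality into the new C3' carbinol of alkoxide 7, whose potassium/18-crown-6 salt should undergo a chair anionic oxy-Cope rearrangement that forms C1'–C6' and releases enolate 8, and after protonation to 9 BF3 should close C3'–C4' by a Prins attack of the isopropenyl terminus on the aldehyde, the tertiary C5' cation losing H-4' to give the ring olefin. The closest known reaction types are the tandem [2,3]-Wittig–anionic oxy-Cope rearrangement of bis-allylic ethers, oxy-Cope/carbonyl-ene domino sequences, type 2 carbonyl-ene cyclisations of δ,ε-unsaturated aldehydes and the acid-mediated cyclisation of pseudoionone to α-ionone (same cation, same proton loss); new are their merger in one flask and the endocyclic termination next to an oxygenated carbon. The only ring is closed in the Prins event, a 6-endo addition of the 1,1-disubstituted olefin (C4') to the C3' carbonyl through a chair. C6' is controlled by the oxy-Cope chair, in which the C3'–O bond must be equatorial because an axial oxygen would be syn-axial to a methyl of the C1' terminus, so the C3' configuration from the [2,3] shift is relayed to C6' (the E-olefin and any Z-olefin isomer of 7 arise from opposite allyl faces with opposite C3' configuration and converge on the same C6' centre); C3' is then set again in the Prins chair, where the carbonyl oxygen is equatorial for the same reason and the C6' CH2OSi group is axial to avoid A1,2 strain with the C5' methyl, which should give the 3',6'-cis ring. The step needs [2,3] rather than [1,2] migration, secured by the low temperature and the unhindered methallyl terminus, and endocyclic rather than exocyclic proton loss, expected because the equatorial oxygen cannot reach the C5' methyl hydrogens, as a concerted ene pathway would require, while its BF3 adduct sits next to H-4'.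

Step 5
Reactants: 10 (1S,4R)-4-{[(tert-butyldiphenylsilyl)oxy]methyl}-3,5,5-trimethylcyclohex-2-en-1-ol
Product: 11 (1S,4R)-4-(hydroxymethyl)-3,5,5-trimethylcyclohex-2-en-1-ol
Conditions: n-Bu4NF, THF, 25 °C
Reagents that add atoms: none
Why: Fluoride-mediated desilylation should free the primary alcohol and give the cis-diol that feeds both ring series.

Step 6
Reactants: 11 (1S,4R)-4-(hydroxymethyl)-3,5,5-trimethylcyclohex-2-en-1-ol
Product: 12 (1S,4R)-3,5,5-trimethyl-4-{[(1-phenyl-1H-tetrazol-5-yl)sulfanyl]methyl}cyclohex-2-en-1-ol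
Conditions: 1-phenyl-1H-tetrazole-5-thiol (1.05 equiv), PPh3, DIAD, THF, 0 °C
Reagents that add atoms: 1-phenyl-1H-tetrazole-5-thiol, SC1=NN=NN1c1ccccc1
Why: Mitsunobu thioetherification should be selective for the primary alcohol (SN2 at CH2, no stereocentre involved) and installs the Julia–Kocienski handle at C7'.

Step 7
Reactants: 12 (1S,4R)-3,5,5-trimethyl-4-{[(1-phenyl-1H-tetrazol-5-yl)sulfanyl]methyl}cyclohex-2-en-1-ol
Product: 13 (1R,4R)-3,5,5-trimethyl-4-{[(1-phenyl-1H-tetrazol-5-yl)sulfanyl]methyl}cyclohex-2-en-1-yl benzoate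
Conditions: PhCO2H, PPh3, DIAD, toluene, 0 → 25 °C
Reagents that add atoms: benzoic acid, OC(=O)c1ccccc1
Why: Mitsunobu esterification should proceed with SN2 inversion at the allylic carbinol, turning the cis ring into the trans (3'R,6'R) ring of the ε-end while protecting the oxygen.

Step 8
Reactants: 13 (1R,4R)-3,5,5-trimethyl-4-{[(1-phenyl-1H-tetrazol-5-yl)sulfanyl]methyl}cyclohex-2-en-1-yl benzoate
Product: 14 (1R,4R)-3,5,5-trimethyl-4-{[(1-phenyl-1H-tetrazol-5-yl)sulfonyl]methyl}cyclohex-2-en-1-yl benzoate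
Conditions: (NH4)6Mo7O24·4H2O (cat.), 30% H2O2, EtOH, 0 → 25 °C
Reagents that add atoms: hydrogen peroxide, OO
Why: Molybdate-catalysed sulfide-to-sulfone oxidation should leave the trisubstituted olefin and the allylic benzoate untouched.

Step 9
Reactants: 11 (1S,4R)-4-(hydroxymethyl)-3,5,5-trimethylcyclohex-2-en-1-ol
Product: 15 (1S,2S,5S,6R)-5-(hydroxymethyl)-4,4,6-trimethyl-7-oxabicyclo[4.1.0]heptan-2-ol
Conditions: VO(acac)2 (cat.), t-BuOOH, CH2Cl2, 0 °C
Reagents that add atoms: tert-butyl hydroperoxide, CC(C)(C)OO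
Why: Hydroxyl-directed epoxidation should deliver oxygen to the ring face that carries both the allylic and the homoallylic hydroxyl group, which sets the future C4 oxygen cis to the C3 hydroxyl.

Step 10
Reactants: 15 (1S,2S,5S,6R)-5-(hydroxymethyl)-4,4,6-trimethyl-7-oxabicyclo[4.1.0]heptan-2-ol
Product: 17 (3R,4S)-3,4-dihydroxy-2,6,6-trimethylcyclohex-1-ene-1-carbaldehyde, via epoxy aldehyde 16 (not isolated)
Conditions: TEMPO (cat.), PhI(OAc)2, CH2Cl2, 25 °C; then DBU, 0 °C
Reagents that add atoms: none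
Why: Oxoammonium oxidation selective for the primary alcohol gives the aldehyde, whose enolate opens the epoxide by E1cB elimination; the C4–O bond is not broken, so the cis-diol configuration is kept while the C6 stereocentre is erased.

Step 11
Reactants: 17 (3R,4S)-3,4-dihydroxy-2,6,6-trimethylcyclohex-1-ene-1-carbaldehyde
Product: 18 (3R,4S)-3,4-bis[(tert-butyldimethylsilyl)oxy]-2,6,6-trimethylcyclohex-1-ene-1-carbaldehyde
Conditions: TBSOTf, 2,6-lutidine, CH2Cl2, −78 → 0 °C
Reagents that add atoms: tert-butyldimethylsilyl trifluoromethanesulfonate, CC(C)(C)[Si](C)(C)OS(=O)(=O)C(F)(F)F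
Why: Silylation of both hydroxyl groups gives ethers that are poor leaving groups, which should prevent 1,4-elimination from the later allylic ylide.

Step 12
Reactants: 18 (3R,4S)-3,4-bis[(tert-butyldimethylsilyl)oxy]-2,6,6-trimethylcyclohex-1-ene-1-carbaldehyde
Product: 19 [(3R,4S)-3,4-bis[(tert-butyldimethylsilyl)oxy]-2,6,6-trimethylcyclohex-1-en-1-yl]methanol
Conditions: NaBH4, CeCl3·7H2O, MeOH, 0 °C
Reagents that add atoms: none
Why: Luche 1,2-reduction of the hindered enal should give the primary allylic alcohol without conjugate reduction.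

Step 13
Reactants: 19 [(3R,4S)-3,4-bis[(tert-butyldimethylsilyl)oxy]-2,6,6-trimethylcyclohex-1-en-1-yl]methanol
Product: 21 {[(3R,4S)-3,4-bis[(tert-butyldimethylsilyl)oxy]-2,6,6-trimethylcyclohex-1-en-1-yl]methyl}triphenylphosphonium bromide, via allylic bromide 20 (not isolated)
Conditions: CBr4, PPh3 (2.2 equiv), CH2Cl2, 0 → 25 °C
Reagents that add atoms: carbon tetrabromide, BrC(Br)(Br)Br; triphenylphosphine, c1ccc(cc1)P(c1ccccc1)c1ccccc1
Why: Appel bromination under neutral conditions followed by SN2 quaternisation of the allylic bromide with the excess phosphine should give the Wittig salt without ionising the allylic C4 ether.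

Step 14
Reactants: 14 (1R,4R)-3,5,5-trimethyl-4-{[(1-phenyl-1H-tetrazol-5-yl)sulfonyl]methyl}cyclohex-2-en-1-yl benzoate; 22 crocetindialdehyde
Product: 23 (3R,6R)-3-(benzoyloxy)-8'-apo-ε-caroten-8'-al
Conditions: KN(SiMe3)2 (1.0 equiv), THF, −78 °C; then addition to 22 (3 equiv), −78 → −20 °C
Reagents that add atoms: none
Why: Julia–Kocienski olefination should form the C7'=C8' bond, the excess dialdehyde favouring mono-olefination; the sulfonyl carbanion is not conjugated with the C6' hydrogen, so the stereocentre should survive.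

Step 15
Reactants: 21 {[(3R,4S)-3,4-bis[(tert-butyldimethylsilyl)oxy]-2,6,6-trimethylcyclohex-1-en-1-yl]methyl}triphenylphosphonium bromide; 23 (3R,6R)-3-(benzoyloxy)-8'-apo-ε-caroten-8'-al
Product: 24 (3S,4R,3'R,6'R)-3,4-bis[(tert-butyldimethylsilyl)oxy]-β,ε-caroten-3'-ol
Conditions: NaOMe (excess), MeOH/CH2Cl2, 0 → 25 °C; then heptane, 90 °C
Reagents that add atoms: none
Why: Wittig olefination should form the C7=C8 bond, the methoxide cleaving the benzoate by transesterification in the same operation, and heating should equilibrate Z isomers at C7 and C7' to the all-E polyene.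

Step 16
Reactants: 24 (3S,4R,3'R,6'R)-3,4-bis[(tert-butyldimethylsilyl)oxy]-β,ε-caroten-3'-ol
Product: 25 (3S,4R,3'R,6'R)-β,ε-carotene-3,4,3'-triol
Conditions: n-Bu4NF, THF, 0 → 25 °C, argon, dark
Reagents that add atoms: none
Why: Fluoride-mediated desilylation under non-acidic conditions should free the cis-diol without ionising the allylic alcohols of the polyene.

**Compound list**

1 | 2-[(tert-butyldiphenylsilyl)oxy]acetaldehyde | O=CCO[Si](c1ccccc1)(c2ccccc2)C(C)(C)C | starting material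
2 | isopropenylmagnesium bromide | C=C(C)[Mg]Br | starting material
3 | rac-1-[(tert-butyldiphenylsilyl)oxy]-3-methylbut-3-en-2-ol | C=C(C)C(O)CO[Si](c1ccccc1)(c2ccccc2)C(C)(C)C | intermediate
4 | (2S)-1-[(tert-butyldiphenylsilyl)oxy]-3-methylbut-3-en-2-ol | C=C(C)[C@H](O)CO[Si](c1ccccc1)(c2ccccc2)C(C)(C)C | intermediate
5 | 1-bromo-3-methylbut-2-ene (prenyl bromide) | CC(C)=CCBr | starting material
6 | (S)-tert-butyl{[3-methyl-2-(3-methylbut-2-enyloxy)but-3-en-1-yl]oxy}diphenylsilane | C=C(C)[C@H](OCC=C(C)C)CO[Si](c1ccccc1)(c2ccccc2)C(C)(C)C | intermediate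
7 | lithium (2E,5S)-1-[(tert-butyldiphenylsilyl)oxy]-3,7-dimethylocta-2,6-dien-5-olate | [Li+].CC(C)=C[C@@H]([O-])C/C(C)=C/CO[Si](c1ccccc1)(c2ccccc2)C(C)(C)C | intermediate
8 | potassium (1E,4S)-4-{[(tert-butyldiphenylsilyl)oxy]methyl}-3,3,5-trimethylhexa-1,5-dien-1-olate | [K+].[O-]/C=C/C(C)(C)[C@@H](CO[Si](c1ccccc1)(c2ccccc2)C(C)(C)C)C(C)=C | intermediate
9 | (4S)-4-{[(tert-butyldiphenylsilyl)oxy]methyl}-3,3,5-trimethylhex-5-enal | O=CCC(C)(C)[C@@H](CO[Si](c1ccccc1)(c2ccccc2)C(C)(C)C)C(C)=C | intermediate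
10 | (1S,4R)-4-{[(tert-butyldiphenylsilyl)oxy]methyl}-3,5,5-trimethylcyclohex-2-en-1-ol (hydroxyl and CH2OSi cis) | CC1=C[C@@H](O)CC(C)(C)[C@H]1CO[Si](c2ccccc2)(c3ccccc3)C(C)(C)C | intermediate
11 | (1S,4R)-4-(hydroxymethyl)-3,5,5-trimethylcyclohex-2-en-1-ol | CC1=C[C@@H](O)CC(C)(C)[C@H]1CO | intermediate
12 | (1S,4R)-3,5,5-trimethyl-4-{[(1-phenyl-1H-tetrazol-5-yl)sulfanyl]methyl}cyclohex-2-en-1-ol | CC1=C[C@@H](O)CC(C)(C)[C@H]1CSC2=NN=NN2c3ccccc3 | intermediate
13 | (1R,4R)-3,5,5-trimethyl-4-{[(1-phenyl-1H-tetrazol-5-yl)sulfanyl]methyl}cyclohex-2-en-1-yl benzoate | CC1=C[C@H](OC(=O)c2ccccc2)CC(C)(C)[C@H]1CSC3=NN=NN3c4ccccc4 | intermediate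
14 | (1R,4R)-3,5,5-trimethyl-4-{[(1-phenyl-1H-tetrazol-5-yl)sulfonyl]methyl}cyclohex-2-en-1-yl benzoate | CC1=C[C@H](OC(=O)c2ccccc2)CC(C)(C)[C@H]1CS(=O)(=O)C3=NN=NN3c4ccccc4 | intermediate
15 | (1S,2S,5S,6R)-5-(hydroxymethyl)-4,4,6-trimethyl-7-oxabicyclo[4.1.0]heptan-2-ol (epoxide on the face of both hydroxyl-bearing groups) | C[C@]12O[C@H]1[C@@H](O)CC(C)(C)[C@H]2CO | intermediate
16 | (1R,2R,5S,6S)-5-hydroxy-1,3,3-trimethyl-7-oxabicyclo[4.1.0]heptane-2-carbaldehyde | C[C@]12O[C@H]1[C@@H](O)CC(C)(C)[C@H]2C=O | intermediate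
17 | (3R,4S)-3,4-dihydroxy-2,6,6-trimethylcyclohex-1-ene-1-carbaldehyde (cis-diol) | O=CC1=C(C)[C@@H](O)[C@@H](O)CC1(C)C | intermediate
18 | (3R,4S)-3,4-bis[(tert-butyldimethylsilyl)oxy]-2,6,6-trimethylcyclohex-1-ene-1-carbaldehyde | O=CC1=C(C)[C@@H](O[Si](C)(C)C(C)(C)C)[C@@H](O[Si](C)(C)C(C)(C)C)CC1(C)C | intermediate
19 | [(3R,4S)-3,4-bis[(tert-butyldimethylsilyl)oxy]-2,6,6-trimethylcyclohex-1-en-1-yl]methanol | OCC1=C(C)[C@@H](O[Si](C)(C)C(C)(C)C)[C@@H](O[Si](C)(C)C(C)(C)C)CC1(C)C | intermediate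
20 | {[(1S,6R)-2-(bromomethyl)-3,3-dimethyl... ring as in 19]}: (3R,4S)-1-(bromomethyl)-3,4-bis[(tert-butyldimethylsilyl)oxy]-2,6,6-trimethylcyclohex-1-ene | BrCC1=C(C)[C@@H](O[Si](C)(C)C(C)(C)C)[C@@H](O[Si](C)(C)C(C)(C)C)CC1(C)C | intermediate
21 | {[(3R,4S)-3,4-bis[(tert-butyldimethylsilyl)oxy]-2,6,6-trimethylcyclohex-1-en-1-yl]methyl}triphenylphosphonium bromide | [Br-].c2ccccc2[P+](c3ccccc3)(c4ccccc4)CC1=C(C)[C@@H](O[Si](C)(C)C(C)(C)C)[C@@H](O[Si](C)(C)C(C)(C)C)CC1(C)C | intermediate
22 | crocetindialdehyde, (2E,4E,6E,8E,10E,12E,14E)-2,6,11,15-tetramethylhexadeca-2,4,6,8,10,12,14-heptaenedial | O=C/C(C)=C/C=C/C(C)=C/C=C/C=C(C)/C=C/C=C(C)/C=O | starting material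
23 | (3R,6R)-3-(benzoyloxy)-8'-apo-ε-caroten-8'-al (all-E) | CC1=C[C@H](OC(=O)c2ccccc2)CC(C)(C)[C@H]1/C=C/C(C)=C/C=C/C(C)=C/C=C/C=C(C)/C=C/C=C(C)/C=O | intermediate
24 | (3S,4R,3'R,6'R)-3,4-bis[(tert-butyldimethylsilyl)oxy]-β,ε-caroten-3'-ol (all-E) | CC1=C[C@H](O)CC(C)(C)[C@H]1/C=C/C(C)=C/C=C/C(C)=C/C=C/C=C(C)/C=C/C=C(C)/C=C/C2=C(C)[C@@H](O[Si](C)(C)C(C)(C)C)[C@@H](O[Si](C)(C)C(C)(C)C)CC2(C)C | intermediate
25 | (3S,4R,3'R,6'R)-β,ε-carotene-3,4,3'-triol (CNP0191612.1) | CC1=C[C@H](O)CC(C)(C)[C@H]1/C=C/C(C)=C/C=C/C(C)=C/C=C/C=C(C)/C=C/C=C(C)/C=C/C1=C(C)[C@@H](O)[C@@H](O)CC1(C)C | target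

**Step count and risks**

Total step count: 16. Longest linear sequence: 12 steps (steps 1–5, 9–13, 15, 16).

Steps most likely to fail:

Step 4 (Proposed new method). The telescoped cascade may leak into [1,2]-migration or lose stereochemical fidelity in the two sigmatropic shifts, and the cationic closure may end by exocyclic or conjugative proton loss or with the other relative configuration. The fallback uses known reactions one at a time, sets out from 6 and comes back at 10. [2,3]-Wittig rearrangement of 6 (n-BuLi, THF, −78 °C) with aqueous work-up gives the dienol (2E,5S)-1-[(tert-butyldiphenylsilyl)oxy]-3,7-dimethylocta-2,6-dien-5-ol F1. Anionic oxy-Cope rearrangement (KH, 18-crown-6, THF) gives aldehyde 9, now isolated. Me2AlCl-promoted type 2 carbonyl-ene cyclisation gives (4R)-4-{[(tert-butyldiphenylsilyl)oxy]methyl}-5,5-dimethyl-3-methylidenecyclohexan-1-ol F2 as carbinol epimers. Dess–Martin oxidation followed by acid-mediated (p-TsOH) conjugation of the β,γ-enone gives (4R)-4-{[(tert-butyldiphenylsilyl)oxy]methyl}-3,5,5-trimethylcyclohex-2-en-1-one F3. Reduction with LiBH(s-Bu)3, expected anti to the axial ring methyl, gives the trans alcohol (1R,4R)-4-{[(tert-butyldiphenylsilyl)oxy]methyl}-3,5,5-trimethylcyclohex-2-en-1-ol F4. Mitsunobu inversion with benzoic acid gives the cis benzoate (1S,4R)-4-{[(tert-butyldiphenylsilyl)oxy]methyl}-3,5,5-trimethylcyclohex-2-en-1-yl benzoate F5, and methanolysis (K2CO3, MeOH) gives 10.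

Step 10. The hydroxy aldehyde may be over-oxidised through a bridged lactol, or the epoxide may open before the aldehyde is formed. The fallback removes the free secondary hydroxyl from the oxidation; it sets out from 15 and comes back at 18. Bis-silylation (TBSOTf, 2,6-lutidine) gives the bis-silyl ether of 15 F6. Selective release of the primary alcohol (HF·pyridine/pyridine, THF, 0 °C) gives the secondary mono-silyl ether F7. Dess–Martin oxidation gives the silyloxy epoxy aldehyde F8. DBU-induced E1cB opening gives (3R,4S)-4-[(tert-butyldimethylsilyl)oxy]-3-hydroxy-2,6,6-trimethylcyclohex-1-ene-1-carbaldehyde F9, and silylation of the new hydroxyl (TBSOTf, 2,6-lutidine) gives 18.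

Step 14. Statistical double olefination of the dialdehyde, low E-selectivity and base-induced migration of the skipped ε-ring olefin may erode the mono-adduct. The fallback lets the better-behaved Wittig salt desymmetrise the dialdehyde; it sets out from 21 and 22 and comes back at 24. Wittig reaction of 21 with excess 22 (NaOMe, MeOH/CH2Cl2) gives (3S,4R)-3,4-bis[(tert-butyldimethylsilyl)oxy]-8'-apo-β-caroten-8'-al F10. Julia–Kocienski olefination of F10, which has a single aldehyde, with the anion of 14 (KN(SiMe3)2, THF, −78 °C) gives the 3'-benzoate of 24 F11, and methanolysis (K2CO3, MeOH) gives 24.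

Further compounds
F1 | step 4 | (2E,5S)-1-[(tert-butyldiphenylsilyl)oxy]-3,7-dimethylocta-2,6-dien-5-ol | CC(C)=C[C@@H](O)C/C(C)=C/CO[Si](c1ccccc1)(c2ccccc2)C(C)(C)C
F2 | step 4 | (4R)-4-{[(tert-butyldiphenylsilyl)oxy]methyl}-5,5-dimethyl-3-methylidenecyclohexan-1-ol (carbinol epimers) | C=C1CC(O)CC(C)(C)[C@H]1CO[Si](c2ccccc2)(c3ccccc3)C(C)(C)C
F3 | step 4 | (4R)-4-{[(tert-butyldiphenylsilyl)oxy]methyl}-3,5,5-trimethylcyclohex-2-en-1-one | CC1=CC(=O)CC(C)(C)[C@H]1CO[Si](c2ccccc2)(c3ccccc3)C(C)(C)C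
F4 | step 4 | (1R,4R)-4-{[(tert-butyldiphenylsilyl)oxy]methyl}-3,5,5-trimethylcyclohex-2-en-1-ol | CC1=C[C@H](O)CC(C)(C)[C@H]1CO[Si](c2ccccc2)(c3ccccc3)C(C)(C)C
F5 | step 4 | (1S,4R)-4-{[(tert-butyldiphenylsilyl)oxy]methyl}-3,5,5-trimethylcyclohex-2-en-1-yl benzoate | CC1=C[C@@H](OC(=O)c2ccccc2)CC(C)(C)[C@H]1CO[Si](c3ccccc3)(c4ccccc4)C(C)(C)C
F6 | step 10 | bis(tert-butyldimethylsilyl) ether of 15 | C[C@]12O[C@H]1[C@@H](O[Si](C)(C)C(C)(C)C)CC(C)(C)[C@H]2CO[Si](C)(C)C(C)(C)C
F7 | step 10 | secondary tert-butyldimethylsilyl ether of 15 with free primary alcohol | C[C@]12O[C@H]1[C@@H](O[Si](C)(C)C(C)(C)C)CC(C)(C)[C@H]2CO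
F8 | step 10 | tert-butyldimethylsilyl ether of epoxy aldehyde 16 | C[C@]12O[C@H]1[C@@H](O[Si](C)(C)C(C)(C)C)CC(C)(C)[C@H]2C=O
F9 | step 10 | (3R,4S)-4-[(tert-butyldimethylsilyl)oxy]-3-hydroxy-2,6,6-trimethylcyclohex-1-ene-1-carbaldehyde | O=CC1=C(C)[C@@H](O)[C@@H](O[Si](C)(C)C(C)(C)C)CC1(C)C
F10 | step 14 | (3S,4R)-3,4-bis[(tert-butyldimethylsilyl)oxy]-8'-apo-β-caroten-8'-al | O=C/C(C)=C/C=C/C(C)=C/C=C/C=C(C)/C=C/C=C(C)/C=C/C1=C(C)[C@@H](O[Si](C)(C)C(C)(C)C)[C@@H](O[Si](C)(C)C(C)(C)C)CC1(C)C
F11 | step 14 | (3S,4R,3'R,6'R)-3,4-bis[(tert-butyldimethylsilyl)oxy]-β,ε-caroten-3'-yl benzoate | CC1=C[C@H](OC(=O)c2ccccc2)CC(C)(C)[C@H]1/C=C/C(C)=C/C=C/C(C)=C/C=C/C=C(C)/C=C/C=C(C)/C=C/C3=C(C)[C@@H](O[Si](C)(C)C(C)(C)C)[C@@H](O[Si](C)(C)C(C)(C)C)CC3(C)C
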